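## Structural features

The target is the ester of a bicyclic eremophilane-type alcohol with (2E,4E,6S)-6-methylocta-2,4-dienoic acid. The core has two six-membered carbocycles that share the C5–C10 bond: ring A (C1, C2, C3, C4, C5, C10) and ring B (C5, C6, C7, C8, C9, C10). A cross-conjugated trienone runs through both rings: the C8 ketone carries the linear C9=C10–C1=C2 diene on one side and the C7 isopropylidene on the other. Three stereocentres stand in a row, C3 (S, acyloxy), C4 (R, methyl) and the quaternary C5 (R, methyl), with all three substituents on the same face of ring A; the fourth, C6' (S) of the acyl chain, is remote. The fragile groups are the allylic C3 ester, the isopropylidene enone (deconjugation), the electrophilic dienone and the α-branched aldehyde from which the dienoate is built (racemisation). The real difficulty is the quaternary C5 next to C4 and C3, together with reaching the dienone oxidation level without a late dehydrogenation. The key step exploits ring B: it is a cyclohex-2-enone in which C5 and C8 are joined by C6–C7 on one side and by the C9=C10 alkene on the other, that is, a 2-methylcyclobutanone (C5, C6, C7, C8) with an alkyne inserted into its C5–C8 bond. Because C10 also belongs to ring A, an alkyne tethered to C5 through C4, C3 and a Z C2=C1 alkene closes both rings in one insertion.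

## Logic of the disconnections

30 to 22 and 28. The acyl C–O bond at C3 is cut. This removes the base- and nucleophile-sensitive dienoate from all carbanion chemistry and splits the target into a core and a chiral-pool side chain. The forward acylation must work on a hindered allylic alcohol without breaking the C3–O bond.

28 to 23 and 24 (through 27 and 25). The C4'=C5' alkene is cut, and the acid is traced to its ethyl ester. The whole diene comes from one four-carbon phosphonate and the stereocentre from a commercial alcohol. The demand is that 25, which racemises easily, is made and consumed without exposure to base.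

22 to 16 and 17 (through 21 and 19). The C7=C11 bond is cut and both silicon groups are put back. C7 is the only enolisable position of 16, so the isopropylidene is a late aldol and dehydration. The demands are conjugated (not isopropenyl) elimination and a single fluoride step that removes silicon from both O3 and C9.

16 to 15 (key step). The C5–C10 and C8–C9 bonds are cut, which opens both rings and leaves a 2-methylcyclobutanone carrying a Z-enyne at C5. The gain is two rings and the complete dienone from an acyclic tether, with no redox adjustment afterwards. The demands are: cleavage of the more substituted C5–C8 bond; insertion at a fully substituted carbon; and a precursor whose C5 is already (R), because C5 is carried through with retention. The design of 15 therefore fixes all three centres as (3S,4R,5R). It keeps the Z-alkene so that the alkyne sits next to C5. It caps the alkyne with a trimethylsilyl group, which shields the terminus from vinylidene chemistry and is later removed together with the O3 silyl group.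

15 to 11 and 14 (through 13 and 12). The C1–C10 sp2–sp bond is cut, and the Z-iodoalkene is traced to the silyl alkyne. The alkyne survives the organometallic steps that an alkenyl iodide would not. The demand is a strictly cis semi-reduction that does not touch the cyclobutanone.

11 to 9 (through 10). The C5–C6 bond (ring expansion of a cyclopropylcarbinol) and the C5–CH3 bond are cut. C5 is thereby reduced to a ketone carbon whose two new substituents arrive in a chosen order. The order matters. Under Felkin–Anh control a nucleophile enters anti to the silyloxy-bearing carbon, and the migrating methylene then enters C5 with inversion. If the cyclopropyl carbon were added to a C5 methyl ketone, this would give the C5 epimer, so a one-step cyclopropylide annulation of that ketone is not used. Adding the methyl group last to the cyclopropyl ketone should give (5R).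

9 to 5 and 6 (through 8 and 7). The C5–C8 bond is cut. All three cyclobutanone carbons besides C5 come from one commercial sulfide. The demand is clean 1,2-addition to an epimerisable aldehyde, followed by an oxidation that spares sulfur.

5 to 1 and 2 (through 4 and 3). The C3–C4 bond is cut, and the C5 aldehyde is traced to a vinyl group. Both secondary stereocentres arise in one catalytic step from two commercial reagents. The demand is anti selectivity and the (3R) sense of induction.

## Other disconnections considered

Alternative 1: The cut is at the angular methyl group. C14 is traced to a cyclopropane methylene bridging C5 and C10, and ring B to a reduced aromatic ring. In the forward sense the tetrasubstituted alkene A1 is treated with Et2Zn and CH2I2. The zinc alkoxide at C3 holds the carbenoid and delivers CH2 to the C5=C10 bond on the hydroxyl face, giving A2 (bonds C5–C14 and C10–C14). Later unmasking of the C8 ketone and acid opening of the C10–C14 bond through the C8 enol would release the C5 methyl cis to O3 together with the C9=C10 enone.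
- In its favour: every step is of a known type, and C5 is set by intramolecular delivery within a ring. That is a safer control element than the open-chain induction of steps 6 and 7, so on control of C5 and on precedent this alternative is the better.
- Against it here: direction is homoallylic and onto a tetrasubstituted alkene, which can be slow. The cyclopropane must open at C10–C14 and not at C5–C14. The route arrives at a 9-en-8-one without C1=C2, so a dehydrogenation next to the C3 oxygen and several ketal and enol-ether adjustments are needed.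
- Comparison: it forms no ring in its key step, against two in the chosen plan. Its mechanism is secure where the chosen one is proposed. Its step count is expected to be about equal once the enantioselective entry to the aromatic precursor and the late oxidation are counted.

Alternative 2: The cut is the C1–C2 bond of ring A. In the forward sense the bis-silyl enol ether A3, which already holds ring B and the quaternary C5, is oxidised at an anode. The dienol ether gives a radical cation whose C1 terminus is captured by C2 of the enol ether, and loss of both silyl groups gives enedione A4.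
- In its favour: it joins two nucleophilic carbons without prefunctionalisation, needs no transition metal and tolerates the neopentyl surroundings of C5. Like the chosen key step it forms no stereocentre, so on that point the two are equal. On operational simplicity the electrolysis is the better.
- Against it here: C4 and C5 must be set beforehand by an intermolecular bond formation that is no easier to control than steps 6 and 7. A4 is at the wrong oxidation level: the C3 ketone must be reduced cis to the C4 methyl, and C1=C2 must be introduced in a molecule with two enolisable ketones. The isopropylidene is still to come.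
- Comparison: one ring and one bond against two rings and two bonds. The reaction class is known where the chosen one is not. It is expected to be about three steps longer after the key step.

Alternative 3: The cut is the C1–C10 bond. In the forward sense the Z-iodoalkene A5, whose quaternary carbon lies in a symmetric cyclohexadienone and is not yet a stereocentre, adds oxidatively to zerovalent palladium generated from Pd(OAc)2 and a phosphine. The alkenylpalladium then adds 6-exo to one of the two diastereotopic enone alkenes (C1–C10), and β-hydride loss restores C9=C10 to give A6.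
- In its favour: C5 is created in the ring-forming step, so no open-chain control of a quaternary centre is needed. On that point this alternative is the better, and its reaction class is known. A5 uses the same C3/C4 chemistry as 13, and A6 already holds the 1,9-dien-8-one.
- Against it here: the choice between the two alkenes rests on how the C4 methyl and C3 silyloxy groups sit in the forming ring and may be modest. β-Hydride loss after syn addition needs epimerisation through a palladium enolate. A6 carries an extra C6=C7 alkene that must be reduced in the presence of the dienone, although a reductive aldol could turn this into the isopropylidene entry, which would be equal to steps 12 and 13. The dienone precursor costs an annulation and a dehydrogenation.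
- Comparison: one ring, one bond and one stereocentre against two rings, two bonds and none. The mechanism is known where the chosen one is proposed. The step count is expected to be similar. This alternative is kept as the fallback for the key step.

Key step: step 11

Remark on the chemistry (assumption): the (R)-configured phosphoric acid is taken to deliver the crotyl group to the Re face of 1, as it does with aryl aldehydes; if the sense is opposite, its enantiomer is used and nothing else changes.

## Route

Step 1
Reactants: 1 3-(trimethylsilyl)prop-2-ynal; 2 (E)-crotylboronic acid pinacol ester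
Product: 3 (3R,4R)-4-methyl-1-(trimethylsilyl)hex-5-en-1-yn-3-ol
Conditions: (R)-TRIP phosphoric acid [(R)-3,3'-bis(2,4,6-triisopropylphenyl)-1,1'-binaphthyl-2,2'-diyl hydrogen phosphate] (5 mol %), 4 Å MS, toluene, −40 °C
Reagents that add atoms: none
Why: Phosphoric acid-catalysed crotylboration through a closed chair transition state, in which the E-crotyl geometry becomes the anti relation of the C3 hydroxyl and C4 methyl and the (R)-acid should direct attack to the Re face (3R, hence 4R). The low temperature keeps the uncatalysed addition to this reactive ynal slow.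

Step 2
Reactants: 3 (3R,4R)-4-methyl-1-(trimethylsilyl)hex-5-en-1-yn-3-ol
Product: 4 tert-butyldimethyl{[(3R,4R)-4-methyl-1-(trimethylsilyl)hex-5-en-1-yn-3-yl]oxy}silane
Conditions: TBSOTf, 2,6-lutidine, CH2Cl2, −78 to 0 °C
Reagents that add atoms: tert-butyldimethylsilyl trifluoromethanesulfonate, CC(C)(C)[Si](C)(C)OS(=O)(=O)C(F)(F)F
Why: Silylation of a hindered secondary propargylic alcohol with the silyl triflate. The bulky, non-chelating silyl ether is what the Felkin-controlled step 6 and the fluoride step 14 need.

Step 3
Reactants: 4 tert-butyldimethyl{[(3R,4R)-4-methyl-1-(trimethylsilyl)hex-5-en-1-yn-3-yl]oxy}silane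
Product: 5 (2S,3R)-3-[(tert-butyldimethylsilyl)oxy]-2-methyl-5-(trimethylsilyl)pent-4-ynal
Conditions: O3, CH2Cl2, −78 °C; then PPh3, −78 °C to rt
Reagents that add atoms: ozone, [O-][O+]=O
Why: Ozonolysis with reductive work-up; the monosubstituted alkene reacts far faster than the silyl alkyne, and the neutral phosphine work-up leaves the α-stereocentre (C4) untouched.

Step 4
Reactants: 5 (2S,3R)-3-[(tert-butyldimethylsilyl)oxy]-2-methyl-5-(trimethylsilyl)pent-4-ynal; 6 cyclopropyl phenyl sulfide
Product: 8 (2R,3R)-3-[(tert-butyldimethylsilyl)oxy]-2-methyl-1-[1-(phenylsulfanyl)cyclopropyl]-5-(trimethylsilyl)pent-4-yn-1-ol (both C1 epimers), via 1-lithiocyclopropyl phenyl sulfide 7 (not isolated)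
Conditions: 6, n-BuLi, THF, 0 °C; then 5, −78 °C
Reagents that add atoms: none
Why: Deprotonation of 6 gives a sulfur-stabilised cyclopropyl carbanion that adds 1,2 to the aldehyde at low temperature. The configuration of the new carbinol carbon does not matter because it is oxidised in step 5.

Step 5
Reactants: 8 (2R,3R)-3-[(tert-butyldimethylsilyl)oxy]-2-methyl-1-[1-(phenylsulfanyl)cyclopropyl]-5-(trimethylsilyl)pent-4-yn-1-ol
Product: 9 (2S,3R)-3-[(tert-butyldimethylsilyl)oxy]-2-methyl-1-[1-(phenylsulfanyl)cyclopropyl]-5-(trimethylsilyl)pent-4-yn-1-one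
Conditions: Dess–Martin periodinane, CH2Cl2, 0 °C to rt
Reagents that add atoms: none
Why: Dess–Martin oxidation under near-neutral conditions, which spares the sulfide and should not epimerise C4 of the β-silyloxy ketone.

Step 6
Reactants: 9 (2S,3R)-3-[(tert-butyldimethylsilyl)oxy]-2-methyl-1-[1-(phenylsulfanyl)cyclopropyl]-5-(trimethylsilyl)pent-4-yn-1-one
Product: 10 (2S,3S,4R)-4-[(tert-butyldimethylsilyl)oxy]-3-methyl-2-[1-(phenylsulfanyl)cyclopropyl]-6-(trimethylsilyl)hex-5-yn-2-ol
Conditions: MeLi, CeCl3, THF, −78 °C
Reagents that add atoms: methyllithium, [Li]C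
Why: Organocerium addition gives clean 1,2-addition to a hindered, enolisable ketone. C5 is set by Felkin–Anh control: the silyloxy-bearing carbon lies anti to the incoming methyl, which passes the C4 hydrogen, and the anti, non-chelating β-silyloxy group reinforces this, so the (2S) carbinol is expected. The methyl is added last on purpose, because adding the cyclopropyl carbon to the corresponding methyl ketone under the same bias would lead to the C5 epimer.

Step 7
Reactants: 10 (2S,3S,4R)-4-[(tert-butyldimethylsilyl)oxy]-3-methyl-2-[1-(phenylsulfanyl)cyclopropyl]-6-(trimethylsilyl)hex-5-yn-2-ol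
Product: 11 (2R)-2-{(2R,3R)-3-[(tert-butyldimethylsilyl)oxy]-5-(trimethylsilyl)pent-4-yn-2-yl}-2-methylcyclobutan-1-one
Conditions: TsOH·H2O (0.2 equiv), water-saturated benzene, 50 °C
Reagents that add atoms: water, O
Why: Acid-induced cyclopropylcarbinyl-to-cyclobutyl ring expansion of a β-hydroxy sulfide: as water leaves C5 the cyclopropane bond anti to it migrates, and the sulfur-stabilised cation is hydrolysed to the ketone with loss of thiophenol. Migration with inversion at C5 turns the carbinol configuration of 10 into the (R) quaternary centre of 11.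

Step 8
Reactants: 11 (2R)-2-{(2R,3R)-3-[(tert-butyldimethylsilyl)oxy]-5-(trimethylsilyl)pent-4-yn-2-yl}-2-methylcyclobutan-1-one
Product: 12 (2R)-2-{(2R,3R)-3-[(tert-butyldimethylsilyl)oxy]-5-iodopent-4-yn-2-yl}-2-methylcyclobutan-1-one
Conditions: NIS, AgNO3 (10 mol %), acetone, rt, dark
Reagents that add atoms: N-iodosuccinimide, O=C1CCC(=O)N1I
Why: Silver-catalysed ipso-iododesilylation of the alkynylsilane. The ketone and the silyl ether are inert to NIS under these neutral conditions, and the sulfide, which would not be, has already left.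

Step 9
Reactants: 12 (2R)-2-{(2R,3R)-3-[(tert-butyldimethylsilyl)oxy]-5-iodopent-4-yn-2-yl}-2-methylcyclobutan-1-one
Product: 13 (2R)-2-{(2R,3R,4Z)-3-[(tert-butyldimethylsilyl)oxy]-5-iodopent-4-en-2-yl}-2-methylcyclobutan-1-one
Conditions: KO2CN=NCO2K, AcOH, pyridine, MeOH, rt
Reagents that add atoms: none
Why: Diimide reduction: syn transfer of H2 to the iodoalkyne gives the Z-iodoalkene. This diimide source contains no hydrazide that could condense with the cyclobutanone.

Step 10
Reactants: 13 (2R)-2-{(2R,3R,4Z)-3-[(tert-butyldimethylsilyl)oxy]-5-iodopent-4-en-2-yl}-2-methylcyclobutan-1-one; 14 ethynyltrimethylsilane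
Product: 15 (2R)-2-{(2R,3S,4Z)-3-[(tert-butyldimethylsilyl)oxy]-7-(trimethylsilyl)hept-4-en-6-yn-2-yl}-2-methylcyclobutan-1-one
Conditions: Pd(PPh3)2Cl2 (3 mol %), CuI (6 mol %), iPr2NH, THF, rt
Reagents that add atoms: none
Why: Sonogashira coupling of the alkenyl iodide at room temperature proceeds with retention of the Z geometry and places the silyl-capped alkyne needed for step 11.

Step 11
Reactants: 15 (2R)-2-{(2R,3S,4Z)-3-[(tert-butyldimethylsilyl)oxy]-7-(trimethylsilyl)hept-4-en-6-yn-2-yl}-2-methylcyclobutan-1-one
Product: 16 (4aR,5R,6S)-6-[(tert-butyldimethylsilyl)oxy]-4a,5-dimethyl-1-(trimethylsilyl)-4,4a,5,6-tetrahydronaphthalen-2(3H)-one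
Conditions: [Rh(C2H4)2Cl]2 (5 mol %), PMe2Ph (20 mol %), 1,4-dioxane, 120 °C, argon
Reagents that add atoms: none
Why: Proposed new method: monovalent rhodium, made small and electron-rich by PMe2Ph, is expected to add oxidatively into the strained acyl C8–C5 bond of 15 to give a five-membered rhodacycle of trivalent rhodium; syn insertion of the pendant alkyne into the Rh–C5 bond closes ring A in a 6-exo mode, and acyl–alkenyl reductive elimination closes ring B by expanding the four-membered ring to the cyclohexenone, so C5–C10 and C8–C9 form in one catalytic event without a new stereocentre. The closest known reactions are rhodium-catalysed cut-and-sew couplings of cyclobutanones with tethered alkynes and nickel-catalysed alkyne insertions into cyclobutanones; what has not been shown is cleavage of the more substituted acyl–quaternary carbon bond with a conjugated Z-enyne as the two-carbon partner. The step needs site selectivity for C5–C8 over C7–C8, and this rests on reversible oxidative addition plus geometry: the Z-alkene holds the alkyne next to C5, only the C5-bound rhodacycle can reach it in a fused mode, and the C7-bound isomer would have to form a bridgehead alkene. C5 has no hydrogen and passes from carbon to rhodium to carbon on one face, so its configuration is retained and the cis relation of the C4 and C5 methyl groups is carried over from 15. Syn insertion puts C5 and C8 cis on the new C9=C10 bond, as the six-membered ring B requires, and the Z-alkene of the tether becomes C1=C2, so the linear dienone arrives directly. The trimethylsilyl cap keeps the alkyne terminus out of vinylidene and oligomerisation pathways and ends on C9. Decarbonylation of the acyl rhodium to a cyclopropane and β-hydride loss from the C5-bound alkyl towards C4 or the methyl group are the side paths, which the small donor phosphine and the intramolecular trap are meant to outrun.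

Step 12
Reactants: 16 (4aR,5R,6S)-6-[(tert-butyldimethylsilyl)oxy]-4a,5-dimethyl-1-(trimethylsilyl)-4,4a,5,6-tetrahydronaphthalen-2(3H)-one; 17 acetone
Product: 19 (4aR,5R,6S)-6-[(tert-butyldimethylsilyl)oxy]-3-(2-hydroxypropan-2-yl)-4a,5-dimethyl-1-(trimethylsilyl)-4,4a,5,6-tetrahydronaphthalen-2(3H)-one (C3 epimers), via lithium enolate 18 (not isolated)
Conditions: LiN(iPr)2, THF, −78 °C; then acetone, −78 °C
Reagents that add atoms: none
Why: Kinetic deprotonation can only take place at C7, since C9 carries silicon and C10 has no hydrogen, and the cross-conjugated lithium enolate adds to acetone in an aldol addition at low temperature. The new C7 stereocentre is removed in step 13.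

Step 13
Reactants: 19 (4aR,5R,6S)-6-[(tert-butyldimethylsilyl)oxy]-3-(2-hydroxypropan-2-yl)-4a,5-dimethyl-1-(trimethylsilyl)-4,4a,5,6-tetrahydronaphthalen-2(3H)-one
Product: 21 (4aR,5R,6S)-6-[(tert-butyldimethylsilyl)oxy]-4a,5-dimethyl-3-(propan-2-ylidene)-1-(trimethylsilyl)-4,4a,5,6-tetrahydronaphthalen-2(3H)-one, via tertiary mesylate 20 (not isolated)
Conditions: MsCl, Et3N, DMAP (cat.), CH2Cl2, 0 °C; then DBU, rt
Reagents that add atoms: none
Why: Mesylation of the tertiary alcohol followed by E1cB elimination through the C7 enolate should give the conjugated, tetrasubstituted isopropylidene and not the isopropenyl isomer.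

Step 14
Reactants: 21 (4aR,5R,6S)-6-[(tert-butyldimethylsilyl)oxy]-4a,5-dimethyl-3-(propan-2-ylidene)-1-(trimethylsilyl)-4,4a,5,6-tetrahydronaphthalen-2(3H)-one
Product: 22 (4aR,5R,6S)-6-hydroxy-4a,5-dimethyl-3-(propan-2-ylidene)-4,4a,5,6-tetrahydronaphthalen-2(3H)-one
Conditions: Bu4NF (3 equiv), wet THF, 0 °C to rt
Reagents that add atoms: none
Why: Fluoride cleaves the secondary silyl ether and, with water present, the C9–Si bond of the α-silyl enone (protodesilylation of a vinylsilane activated by the adjacent carbonyl), so both silicon groups leave in one operation. No stereocentre is involved.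

Step 15
Reactants: 23 (S)-2-methylbutan-1-ol; 24 triethyl 4-phosphonocrotonate
Product: 27 ethyl (2E,4E,6S)-6-methylocta-2,4-dienoate, via (S)-2-methylbutanal 25 (not isolated), via lithiated phosphonate 26 (not isolated)
Conditions: 23, TEMPO (10 mol %), PhI(OAc)2, CH2Cl2, rt; washed solution of 25 added at −78 °C to 24 and LiN(SiMe3)2 in THF, then 0 °C
Reagents that add atoms: none
Why: Oxoammonium oxidation gives the configurationally labile α-branched aldehyde without base, and it is consumed at once in a vinylogous Horner–Wadsworth–Emmons olefination that forms the new alkene E-selectively. The C6 stereocentre comes from 23 and is no longer α to a carbonyl after the olefination.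

Step 16
Reactants: 27 ethyl (2E,4E,6S)-6-methylocta-2,4-dienoate
Product: 28 (2E,4E,6S)-6-methylocta-2,4-dienoic acid
Conditions: LiOH, THF–MeOH–H2O, rt; then 1 M HCl
Reagents that add atoms: lithium hydroxide, [Li+].[OH-]
Why: Saponification; hydroxide attacks the ester carbonyl much faster than it removes the remote C6 hydrogen, so geometry and configuration should be kept.

Step 17
Reactants: 22 (4aR,5R,6S)-6-hydroxy-4a,5-dimethyl-3-(propan-2-ylidene)-4,4a,5,6-tetrahydronaphthalen-2(3H)-one; 28 (2E,4E,6S)-6-methylocta-2,4-dienoic acid
Product: 30 (1R,2S,8aR)-1,8a-dimethyl-6-oxo-7-(propan-2-ylidene)-1,2,6,7,8,8a-hexahydronaphthalen-2-yl (2E,4E,6S)-6-methylocta-2,4-dienoate, via mixed anhydride 29 (not isolated)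
Conditions: 28, 2,4,6-Cl3C6H2COCl, Et3N, toluene, rt; then 22, DMAP, rt
Reagents that add atoms: none
Why: Yamaguchi esterification: DMAP attacks the mixed anhydride at the dienoyl carbonyl and the acylpyridinium acylates the hindered allylic alcohol. The C3–O bond is not broken, so C3 keeps its configuration.

## Compound list

1 | 3-(trimethylsilyl)prop-2-ynal | C[Si](C)(C)C#CC=O | starting material
2 | (E)-crotylboronic acid pinacol ester | C/C=C/CB1OC(C)(C)C(C)(C)O1 | starting material
3 | (3R,4R)-4-methyl-1-(trimethylsilyl)hex-5-en-1-yn-3-ol | C=C[C@@H](C)[C@@H](O)C#C[Si](C)(C)C | intermediate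
4 | tert-butyldimethyl{[(3R,4R)-4-methyl-1-(trimethylsilyl)hex-5-en-1-yn-3-yl]oxy}silane | C=C[C@@H](C)[C@@H](O[Si](C)(C)C(C)(C)C)C#C[Si](C)(C)C | intermediate
5 | (2S,3R)-3-[(tert-butyldimethylsilyl)oxy]-2-methyl-5-(trimethylsilyl)pent-4-ynal | O=C[C@@H](C)[C@@H](O[Si](C)(C)C(C)(C)C)C#C[Si](C)(C)C | intermediate
6 | cyclopropyl phenyl sulfide | C1CC1Sc1ccccc1 | starting material
7 | 1-lithiocyclopropyl phenyl sulfide (not isolated) | [Li]C1(Sc2ccccc2)CC1 | intermediate
8 | (2R,3R)-3-[(tert-butyldimethylsilyl)oxy]-2-methyl-1-[1-(phenylsulfanyl)cyclopropyl]-5-(trimethylsilyl)pent-4-yn-1-ol, both C1 epimers | OC([C@@H](C)[C@@H](O[Si](C)(C)C(C)(C)C)C#C[Si](C)(C)C)C1(Sc2ccccc2)CC1 | intermediate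
9 | (2S,3R)-3-[(tert-butyldimethylsilyl)oxy]-2-methyl-1-[1-(phenylsulfanyl)cyclopropyl]-5-(trimethylsilyl)pent-4-yn-1-one | O=C([C@@H](C)[C@@H](O[Si](C)(C)C(C)(C)C)C#C[Si](C)(C)C)C1(Sc2ccccc2)CC1 | intermediate
10 | (2S,3S,4R)-4-[(tert-butyldimethylsilyl)oxy]-3-methyl-2-[1-(phenylsulfanyl)cyclopropyl]-6-(trimethylsilyl)hex-5-yn-2-ol | C[C@@H]([C@@H](O[Si](C)(C)C(C)(C)C)C#C[Si](C)(C)C)[C@](C)(O)C1(Sc2ccccc2)CC1 | intermediate
11 | (2R)-2-{(2R,3R)-3-[(tert-butyldimethylsilyl)oxy]-5-(trimethylsilyl)pent-4-yn-2-yl}-2-methylcyclobutan-1-one | C[C@@H]([C@@H](O[Si](C)(C)C(C)(C)C)C#C[Si](C)(C)C)[C@@]1(C)CCC1=O | intermediate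
12 | (2R)-2-{(2R,3R)-3-[(tert-butyldimethylsilyl)oxy]-5-iodopent-4-yn-2-yl}-2-methylcyclobutan-1-one | C[C@@H]([C@@H](O[Si](C)(C)C(C)(C)C)C#CI)[C@@]1(C)CCC1=O | intermediate
13 | (2R)-2-{(2R,3R,4Z)-3-[(tert-butyldimethylsilyl)oxy]-5-iodopent-4-en-2-yl}-2-methylcyclobutan-1-one | C[C@@H]([C@@H](O[Si](C)(C)C(C)(C)C)/C=C\I)[C@@]1(C)CCC1=O | intermediate
14 | ethynyltrimethylsilane | C#C[Si](C)(C)C | starting material
15 | (2R)-2-{(2R,3S,4Z)-3-[(tert-butyldimethylsilyl)oxy]-7-(trimethylsilyl)hept-4-en-6-yn-2-yl}-2-methylcyclobutan-1-one | C[C@@H]([C@@H](O[Si](C)(C)C(C)(C)C)/C=C\C#C[Si](C)(C)C)[C@@]1(C)CCC1=O | intermediate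
16 | (4aR,5R,6S)-6-[(tert-butyldimethylsilyl)oxy]-4a,5-dimethyl-1-(trimethylsilyl)-4,4a,5,6-tetrahydronaphthalen-2(3H)-one | CC(C)(C)[Si](C)(C)O[C@H]1C=CC2=C([Si](C)(C)C)C(=O)CC[C@]2(C)[C@H]1C | intermediate
17 | acetone | CC(C)=O | starting material
18 | lithium (4aR,5R,6S)-6-[(tert-butyldimethylsilyl)oxy]-4a,5-dimethyl-1-(trimethylsilyl)-4,4a,5,6-tetrahydronaphthalen-2-olate (not isolated) | CC(C)(C)[Si](C)(C)O[C@H]1C=CC2=C([Si](C)(C)C)C(O[Li])=CC[C@]2(C)[C@H]1C | intermediate
19 | (4aR,5R,6S)-6-[(tert-butyldimethylsilyl)oxy]-3-(2-hydroxypropan-2-yl)-4a,5-dimethyl-1-(trimethylsilyl)-4,4a,5,6-tetrahydronaphthalen-2(3H)-one, C3 epimers | CC(C)(C)[Si](C)(C)O[C@H]1C=CC2=C([Si](C)(C)C)C(=O)C(C(C)(C)O)C[C@]2(C)[C@H]1C | intermediate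
20 | 2-[(4aR,5R,6S)-6-[(tert-butyldimethylsilyl)oxy]-4a,5-dimethyl-2-oxo-1-(trimethylsilyl)-2,3,4,4a,5,6-hexahydronaphthalen-3-yl]propan-2-yl methanesulfonate (not isolated) | CC(C)(C)[Si](C)(C)O[C@H]1C=CC2=C([Si](C)(C)C)C(=O)C(C(C)(C)OS(C)(=O)=O)C[C@]2(C)[C@H]1C | intermediate
21 | (4aR,5R,6S)-6-[(tert-butyldimethylsilyl)oxy]-4a,5-dimethyl-3-(propan-2-ylidene)-1-(trimethylsilyl)-4,4a,5,6-tetrahydronaphthalen-2(3H)-one | CC(C)(C)[Si](C)(C)O[C@H]1C=CC2=C([Si](C)(C)C)C(=O)C(=C(C)C)C[C@]2(C)[C@H]1C | intermediate
22 | (4aR,5R,6S)-6-hydroxy-4a,5-dimethyl-3-(propan-2-ylidene)-4,4a,5,6-tetrahydronaphthalen-2(3H)-one | O[C@H]1C=CC2=CC(=O)C(=C(C)C)C[C@]2(C)[C@H]1C | intermediate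
23 | (S)-2-methylbutan-1-ol | CC[C@H](C)CO | starting material
24 | triethyl 4-phosphonocrotonate [ethyl (E)-4-(diethoxyphosphoryl)but-2-enoate] | CCOC(=O)/C=C/CP(=O)(OCC)OCC | starting material
25 | (S)-2-methylbutanal (not isolated) | CC[C@H](C)C=O | intermediate
26 | lithium salt of the carbanion of 24 (not isolated) | CCOC(=O)/C=C/[CH-]P(=O)(OCC)OCC.[Li+] | intermediate
27 | ethyl (2E,4E,6S)-6-methylocta-2,4-dienoate | CC[C@H](C)/C=C/C=C/C(=O)OCC | intermediate
28 | (2E,4E,6S)-6-methylocta-2,4-dienoic acid | CC[C@H](C)/C=C/C=C/C(=O)O | intermediate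
29 | (2E,4E,6S)-6-methylocta-2,4-dienoic 2,4,6-trichlorobenzoic anhydride (not isolated) | CC[C@H](C)/C=C/C=C/C(=O)OC(=O)c1c(Cl)cc(Cl)cc1Cl | intermediate
30 | (1R,2S,8aR)-1,8a-dimethyl-6-oxo-7-(propan-2-ylidene)-1,2,6,7,8,8a-hexahydronaphthalen-2-yl (2E,4E,6S)-6-methylocta-2,4-dienoate | CC[C@H](C)/C=C/C=C/C(=O)O[C@H]1C=CC2=CC(=O)C(=C(C)C)C[C@]2(C)[C@H]1C | target

## Step count and least certain steps

Total: 17 steps. Longest linear sequence: 15 steps (steps 1 to 14 and step 17).

**Step 11 (key step).** What may go wrong: oxidative addition at the less hindered C7–C8 bond, or decarbonylation and β-hydride loss from the C5-bound alkyl rhodium outrunning the alkyne insertion. The cause is that insertion has to occur at a fully substituted carbon. The fallback uses known chemistry, sets out from 4 and comes back at 22. It postpones the creation of C5 to a Heck desymmetrisation.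
- Tsuji–Wacker oxidation of 4 (PdCl2, CuCl, O2, DMF–H2O) gives the methyl ketone F1.
- Wittig methoxymethylenation (Ph3P=CHOMe) gives the enol ether F2, and mild acid hydrolysis gives the α-methyl aldehyde F3 as an epimer mixture that is of no consequence.
- Robinson annulation with methyl vinyl ketone through the pyrrolidine enamine gives the 4,4-disubstituted cyclohexenone F4, and dehydrogenation with IBX gives the cyclohexadienone F5, in which the quaternary carbon is no longer a stereocentre.
- Iododesilylation (NIS, AgNO3) gives F6, and diimide reduction, which should be faster at the iodoalkyne than at the electron-poor dienone, gives the Z-iodoalkene F7 (the same compound as A5).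
- Heck cyclisation (Pd(OAc)2, PPh3, Et3N, MeCN) onto one of the two diastereotopic enone alkenes gives the trienone F8 (the same compound as A6) and sets C5.
- Conjugate reduction of the disubstituted C6=C7 enone with [(Ph3P)CuH]6 and capture of the copper enolate by acetone give the aldol F9. Dehydration as in step 13 gives F10, and Bu4NF removes the silyl ether to give 22.

**Step 6.** What may go wrong: poor facial selectivity in the methyl addition, because open-chain 1,2-induction at a ketone flanked by two branched carbons rests on a small energy difference; enolisation towards C4 is the second risk. The fallback sets out from 3 and comes back at 11. It replaces Felkin control by 1,3-chelation control and reverses the order in which the two C5 substituents arrive.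
- 3 is converted into its 4-methoxybenzyl ether F11 (4-methoxybenzyl trichloroacetimidate, catalytic CF3SO3H), and Tsuji–Wacker oxidation gives the methyl ketone F12.
- 7 is transmetalated with MgBr2·OEt2 to [1-(phenylsulfanyl)cyclopropyl]magnesium bromide F13 and added to the MgBr2 chelate of F12 in CH2Cl2 at −78 °C. The reagent should enter anti to the C4 methyl group of the six-membered chelate and give the carbinol F14 with the same C5 configuration as 10.
- Ring expansion as in step 7 gives F15, DDQ removes the benzyl ether to give F16, and TBSOTf with 2,6-lutidine returns 11.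

**Step 7.** What may go wrong: loss of configurational fidelity if a free tertiary cyclopropylcarbinyl cation lives long enough to be attacked on either face, and partial loss of the silyl ether under protic acid. The fallback sets out from 10 and comes back at 11. It runs the rearrangement under aprotic Lewis acid conditions through an epoxide.
- S-Methylation with Me3OBF4 gives the sulfonium salt F17.
- Base (KOH) lets the C5 alkoxide displace thioanisole at the cyclopropane carbon to give the oxaspiropentane F18, with C5 unchanged.
- LiBF4 in benzene should rearrange F18 to 11 with inversion at C5, as in the main route.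

**Step 14.** What may go wrong: incomplete cleavage of the C9–Si bond, or base-induced deconjugation of the isopropylidene by basic fluoride. The fallback sets out from 21 and comes back at 30. It separates the two desilylations and makes the second one acid-mediated.
- HF·pyridine in THF cleaves only the silyl ether to give F19.
- Esterification as in step 17 gives F20.
- CF3CO2H in CH2Cl2 then removes the C9 silyl group last by ipso-protodesilylation, whose β-silyl cation at C10 is allylic, to give 30.

## Further compounds

F1 | step 11 | (3S,4R)-4-[(tert-butyldimethylsilyl)oxy]-3-methyl-6-(trimethylsilyl)hex-5-yn-2-one | CC(=O)[C@@H](C)[C@@H](O[Si](C)(C)C(C)(C)C)C#C[Si](C)(C)C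
F2 | step 11 | tert-butyl{[(3R,4R)-6-methoxy-4,5-dimethyl-1-(trimethylsilyl)hex-5-en-1-yn-3-yl]oxy}dimethylsilane, E/Z mixture | COC=C(C)[C@@H](C)[C@@H](O[Si](C)(C)C(C)(C)C)C#C[Si](C)(C)C
F3 | step 11 | (3R,4R)-4-[(tert-butyldimethylsilyl)oxy]-2,3-dimethyl-6-(trimethylsilyl)hex-5-ynal, C2 epimers | O=CC(C)[C@@H](C)[C@@H](O[Si](C)(C)C(C)(C)C)C#C[Si](C)(C)C
F4 | step 11 | 4-{(2R,3R)-3-[(tert-butyldimethylsilyl)oxy]-5-(trimethylsilyl)pent-4-yn-2-yl}-4-methylcyclohex-2-en-1-one, C4 epimers | C[C@@H]([C@@H](O[Si](C)(C)C(C)(C)C)C#C[Si](C)(C)C)C1(C)CCC(=O)C=C1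
F5 | step 11 | 4-{(2R,3R)-3-[(tert-butyldimethylsilyl)oxy]-5-(trimethylsilyl)pent-4-yn-2-yl}-4-methylcyclohexa-2,5-dien-1-one | C[C@@H]([C@@H](O[Si](C)(C)C(C)(C)C)C#C[Si](C)(C)C)C1(C)C=CC(=O)C=C1
F6 | step 11 | 4-{(2R,3R)-3-[(tert-butyldimethylsilyl)oxy]-5-iodopent-4-yn-2-yl}-4-methylcyclohexa-2,5-dien-1-one | C[C@@H]([C@@H](O[Si](C)(C)C(C)(C)C)C#CI)C1(C)C=CC(=O)C=C1
F7 | step 11 | 4-{(2R,3R,4Z)-3-[(tert-butyldimethylsilyl)oxy]-5-iodopent-4-en-2-yl}-4-methylcyclohexa-2,5-dien-1-one | C[C@@H]([C@@H](O[Si](C)(C)C(C)(C)C)/C=C\I)C1(C)C=CC(=O)C=C1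
F8 | step 11 | (4aR,5R,6S)-6-[(tert-butyldimethylsilyl)oxy]-4a,5-dimethyl-5,6-dihydronaphthalen-2(4aH)-one | CC(C)(C)[Si](C)(C)O[C@H]1C=CC2=CC(=O)C=C[C@]2(C)[C@H]1C
F9 | step 11 | (4aR,5R,6S)-6-[(tert-butyldimethylsilyl)oxy]-3-(2-hydroxypropan-2-yl)-4a,5-dimethyl-4,4a,5,6-tetrahydronaphthalen-2(3H)-one, C3 epimers | CC(C)(C)[Si](C)(C)O[C@H]1C=CC2=CC(=O)C(C(C)(C)O)C[C@]2(C)[C@H]1C
F10 | step 11 | (4aR,5R,6S)-6-[(tert-butyldimethylsilyl)oxy]-4a,5-dimethyl-3-(propan-2-ylidene)-4,4a,5,6-tetrahydronaphthalen-2(3H)-one | CC(C)(C)[Si](C)(C)O[C@H]1C=CC2=CC(=O)C(=C(C)C)C[C@]2(C)[C@H]1C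
F11 | step 6 | 1-methoxy-4-({[(3R,4R)-4-methyl-1-(trimethylsilyl)hex-5-en-1-yn-3-yl]oxy}methyl)benzene | C=C[C@@H](C)[C@@H](OCc1ccc(OC)cc1)C#C[Si](C)(C)C
F12 | step 6 | (3S,4R)-4-[(4-methoxybenzyl)oxy]-3-methyl-6-(trimethylsilyl)hex-5-yn-2-one | CC(=O)[C@@H](C)[C@@H](OCc1ccc(OC)cc1)C#C[Si](C)(C)C
F13 | step 6 | [1-(phenylsulfanyl)cyclopropyl]magnesium bromide | Br[Mg]C1(Sc2ccccc2)CC1
F14 | step 6 | (2S,3S,4R)-4-[(4-methoxybenzyl)oxy]-3-methyl-2-[1-(phenylsulfanyl)cyclopropyl]-6-(trimethylsilyl)hex-5-yn-2-ol | C[C@@H]([C@@H](OCc1ccc(OC)cc1)C#C[Si](C)(C)C)[C@](C)(O)C1(Sc2ccccc2)CC1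
F15 | step 6 | (2R)-2-{(2R,3R)-3-[(4-methoxybenzyl)oxy]-5-(trimethylsilyl)pent-4-yn-2-yl}-2-methylcyclobutan-1-one | C[C@@H]([C@@H](OCc1ccc(OC)cc1)C#C[Si](C)(C)C)[C@@]1(C)CCC1=O
F16 | step 6 | (2R)-2-[(2R,3R)-3-hydroxy-5-(trimethylsilyl)pent-4-yn-2-yl]-2-methylcyclobutan-1-one | C[C@@H]([C@@H](O)C#C[Si](C)(C)C)[C@@]1(C)CCC1=O
F17 | step 7 | {1-[(2S,3S,4R)-4-[(tert-butyldimethylsilyl)oxy]-2-hydroxy-3-methyl-6-(trimethylsilyl)hex-5-yn-2-yl]cyclopropyl}(methyl)phenylsulfonium tetrafluoroborate, both configurations at sulfur | C[C@@H]([C@@H](O[Si](C)(C)C(C)(C)C)C#C[Si](C)(C)C)[C@](C)(O)C1([S+](C)c2ccccc2)CC1.F[B-](F)(F)F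
F18 | step 7 | (2S)-2-{(2S,3R)-3-[(tert-butyldimethylsilyl)oxy]-5-(trimethylsilyl)pent-4-yn-2-yl}-2-methyl-1-oxaspiro[2.2]pentane | C[C@@H]([C@@H](O[Si](C)(C)C(C)(C)C)C#C[Si](C)(C)C)[C@]1(C)OC12CC2
F19 | step 14 | (4aR,5R,6S)-6-hydroxy-4a,5-dimethyl-3-(propan-2-ylidene)-1-(trimethylsilyl)-4,4a,5,6-tetrahydronaphthalen-2(3H)-one | O[C@H]1C=CC2=C([Si](C)(C)C)C(=O)C(=C(C)C)C[C@]2(C)[C@H]1C
F20 | step 14 | (1R,2S,8aR)-1,8a-dimethyl-6-oxo-7-(propan-2-ylidene)-5-(trimethylsilyl)-1,2,6,7,8,8a-hexahydronaphthalen-2-yl (2E,4E,6S)-6-methylocta-2,4-dienoate | CC[C@H](C)/C=C/C=C/C(=O)O[C@H]1C=CC2=C([Si](C)(C)C)C(=O)C(=C(C)C)C[C@]2(C)[C@H]1C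
A1 | alternative 1 | (5'R,6'S)-5'-methyl-3',4',5',6',7',8'-hexahydro-1'H-spiro[1,3-dioxolane-2,2'-naphthalen]-6'-ol (C5=C10 alkene, C8 ethylene ketal, cis C3 hydroxyl and C4 methyl) | C[C@H]1[C@@H](O)CCC2=C1CCC1(OCCO1)C2
A2 | alternative 1 | C5,C10-methano-bridged decalin: (3S,4R)-3-hydroxy-4-methyl compound with a cyclopropane across C5 and C10 cis to the hydroxyl and an ethylene ketal at C8 (eremophilane numbering) | C[C@H]1[C@@H](O)CC[C@@]23C[C@@]12CCC4(OCCO4)C3
A3 | alternative 2 | trimethyl{[(4R)-4-methyl-3-methylidene-4-[(2R)-3-(trimethylsilyloxy)but-3-en-2-yl]cyclohex-1-en-1-yl]oxy}silane | C[C@@H](C(=C)O[Si](C)(C)C)[C@@]1(C)CCC(O[Si](C)(C)C)=CC1=C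
A4 | alternative 2 | (4aR,5R)-4a,5-dimethyl-4,4a,7,8-tetrahydronaphthalene-2,6(3H,5H)-dione | C[C@H]1C(=O)CCC2=CC(=O)CC[C@]12C
A5 | alternative 3 | 4-{(2R,3R,4Z)-3-[(tert-butyldimethylsilyl)oxy]-5-iodopent-4-en-2-yl}-4-methylcyclohexa-2,5-dien-1-one | C[C@@H]([C@@H](O[Si](C)(C)C(C)(C)C)/C=C\I)C1(C)C=CC(=O)C=C1
A6 | alternative 3 | (4aR,5R,6S)-6-[(tert-butyldimethylsilyl)oxy]-4a,5-dimethyl-5,6-dihydronaphthalen-2(4aH)-one | CC(C)(C)[Si](C)(C)O[C@H]1C=CC2=CC(=O)C=C[C@]2(C)[C@H]1C
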